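**Retrosynthetic overview**

1. Conventions: ring A is the arene with one OH, ring B the arene with two OH, and the tether is counted C1 (on ring B) to C16 (on ring A). Target ⇒ its tri-O-methyl ether (BBr3) ⇒ a macrocyclic C10=C11 alkene with a temporary OAc on C1; one hydrogenation saturates the alkene and hydrogenolyses the benzylic C1–O bond.
2. Key disconnection: ring-closing metathesis across C10=C11 of an acyclic diaryl-ether diene. It forms the only ring the route has to make, the 22-membered ring (C1–C16, three ring A atoms, the bridging O, two ring B atoms); rings A and B are bought as arenes.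
3. Diene ⇒ dec-9-enyl Grignard addition to a diaryl-ether aldehyde (the CHO carbon becomes C1) ⇒ Ullmann C–O coupling of a ring A phenol with 2-bromo-3,5-dimethoxybenzaldehyde, whose formyl group activates the C–Br bond.
4. Ring A phenol ⇒ copper-catalysed coupling of 3,5-dimethoxybenzyl bromide with hex-5-enylmagnesium bromide (the benzylic CH2 becomes C16), then thiolate mono-demethylation.
5. Enabling feature: C1–C16 is a bare (CH2)16 chain with no branch, heteroatom or stereocentre, so C10–C11 can be made as an alkene of either geometry and then reduced. The tether leaves ring B ortho and ring A meta to the bridging oxygen, so the bent C–O–C hinge holds both chain origins on one side and the large ring should close without strain.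

Key step: step 5

Remark on the chemistry: the target has no stereocentre; the one stereocentre met on the way (C1 of the Grignard adduct and of the metathesis product) is made as a racemate and erased by the hydrogenation. 2-Bromo-3,5-dimethoxybenzaldehyde is taken as a catalogue compound.

**Route**

Step 1
Reactants: 1 6-bromohex-1-ene; 2 1-(bromomethyl)-3,5-dimethoxybenzene (3,5-dimethoxybenzyl bromide)
Product: 4 1-(hept-6-en-1-yl)-3,5-dimethoxybenzene, via hex-5-en-1-ylmagnesium bromide 3 (not isolated)
Conditions: 1, Mg, THF, rt to 40 °C; then slow addition to 2, Li2CuCl4 (3 mol%), THF, −20 °C to rt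
Reagents that add atoms: none
Why: Kochi-type copper-catalysed sp3–sp3 cross-coupling of a primary alkyl Grignard reagent with a benzylic bromide is fast at low temperature and leaves the terminal alkene and the aryl methyl ethers untouched, and slow addition keeps Wurtz homocoupling low; no stereocentre is formed.

Step 2
Reactants: 4 1-(hept-6-en-1-yl)-3,5-dimethoxybenzene
Product: 5 3-(hept-6-en-1-yl)-5-methoxyphenol
Conditions: NaSEt (3 equiv), DMF, 140 °C; then aq. HCl
Reagents that add atoms: none
Why: Thiolate SN2 demethylation of an aryl methyl ether should stop after one cleavage, because the phenoxide formed deactivates the second methoxy group, as is standard for 5-alkylresorcinol dimethyl ethers; the isolated alkene is inert to the thiolate.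

Step 3
Reactants: 5 3-(hept-6-en-1-yl)-5-methoxyphenol; 6 2-bromo-3,5-dimethoxybenzaldehyde
Product: 7 2-[3-(hept-6-en-1-yl)-5-methoxyphenoxy]-3,5-dimethoxybenzaldehyde
Conditions: CuI (copper monoiodide, 10 mol%), N,N-dimethylglycine hydrochloride (30 mol%), Cs2CO3 (2 equiv), 1,4-dioxane, 100 °C
Reagents that add atoms: none
Why: Ullmann-type copper-catalysed C–O coupling; the ortho formyl group activates the C–Br bond toward oxidative addition to monovalent copper and coordinates the metal, which offsets the two ortho substituents, while the phenol is unhindered and the terminal alkene takes no part.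

Step 4
Reactants: 7 2-[3-(hept-6-en-1-yl)-5-methoxyphenoxy]-3,5-dimethoxybenzaldehyde; 8 10-bromodec-1-ene
Product: 11 rac-1-{2-[3-(hept-6-en-1-yl)-5-methoxyphenoxy]-3,5-dimethoxyphenyl}undec-10-en-1-yl acetate, via dec-9-en-1-ylmagnesium bromide 9 (not isolated), via bromomagnesium alkoxide 10 (not isolated)
Conditions: 8, Mg, THF, rt; then 7, THF, −78 to 0 °C; then Ac2O (3 equiv), DMAP (cat.), 0 °C to rt
Reagents that add atoms: acetic anhydride, CC(=O)OC(C)=O
Why: Grignard 1,2-addition to a non-enolisable aryl aldehyde followed by O-acylation of the magnesium alkoxide in the same flask; the new stereocentre at C1 forms without control (racemate) and is deliberately temporary, since step 6 removes its oxygen.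

Step 5
Reactants: 11 rac-1-{2-[3-(hept-6-en-1-yl)-5-methoxyphenoxy]-3,5-dimethoxyphenyl}undec-10-en-1-yl acetate
Product: 12 rac-1-acetoxy-10,11-didehydro-tri-O-methylgrevirobstol B (22-membered cyclophane, OAc on C1, C10=C11 as an E/Z mixture)
Conditions: RuCl2(=CHPh)(PCy3)(H2IMes) (second-generation Grubbs catalyst, 5 mol%), 1,4-benzoquinone (10 mol%), CH2Cl2 (final 1 mM, slow addition of 11), 40 °C
Reagents that add atoms: none
Why: Olefin metathesis by the Chauvin mechanism: the ruthenium benzylidene initiates on one of the two monosubstituted vinyl groups, the resulting alkylidene adds intramolecularly to the other vinyl group ([2+2] to a ruthenacyclobutane, then retro-[2+2]), and loss of ethene makes the closure practically irreversible. The closest known reaction type is macrocyclic ring-closing metathesis of α,ω-dienes to 20- to 24-membered cyclophanes and macrocyclic musks. The single ring closed is the 22-membered ring, in an end-to-end closure of the two chain termini that makes C10=C11 an endocyclic double bond. No stereocentre is created; the alkene geometry is not controlled and need not be, because step 6 removes it, and the racemic C1 centre is untouched. The selectivity needed is ring closure over oligomerisation and freedom from double-bond migration: high dilution with slow addition, the ortho/meta hinge at the bridging oxygen that keeps the chain ends on one side, the absence of any other reactive alkene (no styrene, no allylic heteroatom), and 1,4-benzoquinone as a scavenger of ruthenium hydrides should secure it.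

Step 6
Reactants: 12 rac-1-acetoxy-10,11-didehydro-tri-O-methylgrevirobstol B
Product: 13 tri-O-methylgrevirobstol B (saturated 22-membered cyclophane, all three phenols as methyl ethers)
Conditions: H2 (4 atm), Pd/C (palladium on carbon, 10 wt% Pd), EtOH/EtOAc, 40 °C
Reagents that add atoms: none
Why: Heterogeneous hydrogenation saturates the disubstituted C10=C11 alkene of either geometry, and the benzylic C1–OAc bond is cleaved by hydrogenolysis on palladium in the way benzyl esters are, which also erases the C1 stereocentre; aryl methyl ethers and the diaryl ether are stable, and acid is left out because an ionised C1 could alkylate ring A to a xanthene.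

Step 7
Reactants: 13 tri-O-methylgrevirobstol B
Product: 14 grevirobstol B
Conditions: BBr3 (6 equiv), CH2Cl2, −78 °C to rt; then H2O
Reagents that add atoms: none
Why: Lewis-acid demethylation with BBr3 (O–B complexation, then bromide SN2 attack at methyl) cleaves all three aryl methyl ethers, while the diaryl ether, which has no sp3 carbon on oxygen, and the saturated tether are inert; the target has no stereocentre.

**Compound list**

1 | 6-bromohex-1-ene | C=CCCCCBr | starting material
2 | 1-(bromomethyl)-3,5-dimethoxybenzene | COc1cc(CBr)cc(OC)c1 | starting material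
3 | hex-5-en-1-ylmagnesium bromide | C=CCCCC[Mg]Br | intermediate
4 | 1-(hept-6-en-1-yl)-3,5-dimethoxybenzene | COc1cc(CCCCCC=C)cc(OC)c1 | intermediate
5 | 3-(hept-6-en-1-yl)-5-methoxyphenol | COc1cc(O)cc(CCCCCC=C)c1 | intermediate
6 | 2-bromo-3,5-dimethoxybenzaldehyde | COc1cc(C=O)c(Br)c(OC)c1 | starting material
7 | 2-[3-(hept-6-en-1-yl)-5-methoxyphenoxy]-3,5-dimethoxybenzaldehyde | COc1cc(C=O)c(Oc2cc(OC)cc(CCCCCC=C)c2)c(OC)c1 | intermediate
8 | 10-bromodec-1-ene | C=CCCCCCCCCBr | starting material
9 | dec-9-en-1-ylmagnesium bromide | C=CCCCCCCCC[Mg]Br | intermediate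
10 | bromomagnesium rac-1-{2-[3-(hept-6-en-1-yl)-5-methoxyphenoxy]-3,5-dimethoxyphenyl}undec-10-en-1-olate | COc1cc(C(CCCCCCCCC=C)O[Mg]Br)c(Oc2cc(OC)cc(CCCCCC=C)c2)c(OC)c1 | intermediate
11 | rac-1-{2-[3-(hept-6-en-1-yl)-5-methoxyphenoxy]-3,5-dimethoxyphenyl}undec-10-en-1-yl acetate | COc1cc(C(CCCCCCCCC=C)OC(C)=O)c(Oc2cc(OC)cc(CCCCCC=C)c2)c(OC)c1 | intermediate
12 | rac-1-acetoxy-10,11-didehydro-tri-O-methylgrevirobstol B (E/Z mixture expected, E isomer drawn; racemic at C1) | COc1cc2cc(c1)Oc1c(OC)cc(OC)cc1C(OC(C)=O)CCCCCCCC/C=C/CCCCC2 | intermediate
13 | tri-O-methylgrevirobstol B | COc1cc2cc(c1)Oc1c(OC)cc(OC)cc1CCCCCCCCCCCCCCCC2 | intermediate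
14 | grevirobstol B | Oc1cc2cc(c1)Oc1c(O)cc(O)cc1CCCCCCCCCCCCCCCC2 | target

**Step count and risks**

Total step count: 7. Longest linear sequence: 7 steps (steps 1 to 7; compounds 1, 2, 6 and 8 are used as bought).

Steps most likely to fail:

1. Step 5. Process at risk: intermolecular metathesis (oligomers, cyclic dimers) outrunning the ring closure, and ruthenium-hydride-induced migration of the terminal double bonds before closure, which would give ring-contracted homologues. The fallback sets out from 11 and comes back at 12. Lemieux–Johnson cleavage of both vinyl groups (OsO4 cat., NaIO4, 2,6-lutidine, dioxane/H2O) should give rac-1-{2-[3-methoxy-5-(6-oxohexyl)phenoxy]-3,5-dimethoxyphenyl}-10-oxodecyl acetate F1. An intramolecular McMurry coupling (TiCl3(DME)1.5, Zn–Cu couple, DME, reflux, syringe-pump addition) should then close the same 22-membered ring by forming C10=C11, giving 12.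

2. Step 6. Process at risk: stalling of the C1–O hydrogenolysis at the hindered secondary benzylic acetate once the alkene is saturated, or ionisation at C1 on an acidic catalyst surface followed by intramolecular Friedel–Crafts attack on ring A. The fallback sets out from 7 and comes back at 13; it takes the oxygen off C1 before the ring closure. NaBH4 in MeOH should reduce 7 to {2-[3-(hept-6-en-1-yl)-5-methoxyphenoxy]-3,5-dimethoxyphenyl}methanol F2. CBr4/PPh3 in CH2Cl2 should give 1-(bromomethyl)-2-[3-(hept-6-en-1-yl)-5-methoxyphenoxy]-3,5-dimethoxybenzene F3. Li2CuCl4-catalysed coupling with the Grignard reagent 9 (made from 8 as in step 4, coupled as in step 1) should give 2-[3-(hept-6-en-1-yl)-5-methoxyphenoxy]-1,5-dimethoxy-3-(undec-10-en-1-yl)benzene F4. Ring-closing metathesis under the conditions of step 5 should give 10,11-didehydro-tri-O-methylgrevirobstol B F5, and plain hydrogenation (H2, Pd/C, EtOAc) then leads to 13.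

3. Step 3. Process at risk: slow oxidative addition of monovalent copper into a C–Br bond flanked by two ortho substituents, so that protodebromination and base-induced decay of the aldehyde compete. The fallback sets out from 5 and comes back at 7; it is a metal-free nucleophilic aromatic substitution. Electrophilic fluorination of commercial 3,5-dimethoxybenzaldehyde with Selectfluor in MeCN should give 2-fluoro-3,5-dimethoxybenzaldehyde F6 (fluorination ortho to the carbonyl group and para to a methoxy group). The phenoxide of 5 (K2CO3, DMSO, 120 °C) should then displace the fluoride, activated by the ortho formyl group, by addition–elimination to give 7.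

**Further compounds**

F1 | step 5 | rac-1-{2-[3-methoxy-5-(6-oxohexyl)phenoxy]-3,5-dimethoxyphenyl}-10-oxodecyl acetate | COc1cc(C(CCCCCCCCC=O)OC(C)=O)c(Oc2cc(OC)cc(CCCCCC=O)c2)c(OC)c1
F2 | step 6 | {2-[3-(hept-6-en-1-yl)-5-methoxyphenoxy]-3,5-dimethoxyphenyl}methanol | COc1cc(CO)c(Oc2cc(OC)cc(CCCCCC=C)c2)c(OC)c1
F3 | step 6 | 1-(bromomethyl)-2-[3-(hept-6-en-1-yl)-5-methoxyphenoxy]-3,5-dimethoxybenzene | COc1cc(CBr)c(Oc2cc(OC)cc(CCCCCC=C)c2)c(OC)c1
F4 | step 6 | 2-[3-(hept-6-en-1-yl)-5-methoxyphenoxy]-1,5-dimethoxy-3-(undec-10-en-1-yl)benzene | COc1cc(CCCCCCCCCC=C)c(Oc2cc(OC)cc(CCCCCC=C)c2)c(OC)c1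
F5 | step 6 | 10,11-didehydro-tri-O-methylgrevirobstol B (E/Z mixture expected, E isomer drawn) | COc1cc2cc(c1)Oc1c(OC)cc(OC)cc1CCCCCCCCC/C=C/CCCCC2
F6 | step 3 | 2-fluoro-3,5-dimethoxybenzaldehyde | COc1cc(C=O)c(F)c(OC)c1
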